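**Retrosynthetic overview**
- The target is cut at the C–H bond of the carbinol carbon that sits between imidazole C4 and the 4-methoxyphenyl ring. This doubly benzylic C–OH, pushed by the 2-aminoimidazole ring and the anisyl ring, ionises easily, so it is made in the last operation from the C4 aroyl ketone by asymmetric transfer hydrogenation.
- The ketone is cut at the exocyclic N–C amidine bond: the 2-amino-4-aroylimidazole is condensed with 1-methylparabanic acid, which delivers the imidazole-2,5-dione ring intact.
- The C2–N bond comes from C2 lithiation and azide transfer at the carbinol oxidation level (no carbonyl present), followed by oxidation to the ketone and azide reduction.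
- The carbon skeleton comes from 4,5-diiodo-1-methylimidazole by two iodine–magnesium exchanges, C5 first and C4 second, each trapped with 4-methoxybenzaldehyde.
- No ring is formed in the route: the imidazole ring and the imidazoledione ring are both bought and only decorated.

Key step: step 8

Assumptions: 4,5-diiodo-1-methyl-1H-imidazole is taken as a catalogue compound (otherwise it is one N-methylation away from symmetric 4,5-diiodoimidazole). The catalyst in step 8 is defined as the enantiomer that gives 16; the configuration of the product would be checked.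

Step 1
Reactants: 1 4,5-diiodo-1-methyl-1H-imidazole; 2 4-methoxybenzaldehyde
Product: 4 racemic (4-iodo-1-methyl-1H-imidazol-5-yl)(4-methoxyphenyl)methanol, via (4-iodo-1-methylimidazol-5-yl)magnesium bromide 3 (not isolated)
Conditions: EtMgBr (1.05 equiv), THF, 0 °C to rt; then 2, rt; then H2O
Reagents that add atoms: none
Why: Iodine–magnesium exchange should occur selectively at C5, next to the N-methyl group, and the resulting Grignard reagent adds to the aldehyde (Grignard 1,2-addition); the new carbinol centre is racemic and is removed in step 2.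

Step 2
Reactants: 4 racemic (4-iodo-1-methyl-1H-imidazol-5-yl)(4-methoxyphenyl)methanol
Product: 5 4-iodo-5-(4-methoxybenzyl)-1-methyl-1H-imidazole
Conditions: Et3SiH (3 equiv), CF3CO2H, CH2Cl2, rt to 40 °C
Reagents that add atoms: none
Why: Ionic hydrogenation: acid ionises the carbinol to a 4-methoxybenzyl-type cation that is trapped by silane hydride, while the C4 iodide and the aryl ether are inert.

Step 3
Reactants: 5 4-iodo-5-(4-methoxybenzyl)-1-methyl-1H-imidazole; 2 4-methoxybenzaldehyde
Product: 7 racemic [5-(4-methoxybenzyl)-1-methyl-1H-imidazol-4-yl](4-methoxyphenyl)methanol, via [5-(4-methoxybenzyl)-1-methylimidazol-4-yl]magnesium chloride 6 (not isolated)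
Conditions: i-PrMgCl·LiCl (1.2 equiv), THF, 0 °C to rt; then 2, 0 °C to rt; then H2O
Reagents that add atoms: none
Why: A second iodine–magnesium exchange with the LiCl-activated Grignard reagent at the remaining C4 iodide, followed by 1,2-addition to the aldehyde, gives the carbinol as a racemate; this centre is erased in step 5.

Step 4
Reactants: 7 racemic [5-(4-methoxybenzyl)-1-methyl-1H-imidazol-4-yl](4-methoxyphenyl)methanol
Product: 10 racemic [2-azido-5-(4-methoxybenzyl)-1-methyl-1H-imidazol-4-yl](4-methoxyphenyl)methanol, via C2-lithio lithium alkoxide 8 (not isolated), via lithium tosyltriazenide 9 (not isolated)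
Conditions: n-BuLi (2.2 equiv), THF, −78 °C; TsN3 (1.3 equiv), −78 °C to 0 °C; then H2O; product kept cold and dark and used promptly
Reagents that add atoms: tosyl azide (4-methylbenzenesulfonyl azide), Cc1ccc(cc1)S(=O)(=O)N=[N+]=[N-]
Why: After the hydroxyl is deprotonated, the second equivalent of base removes the most acidic ring proton at C2 between the two nitrogens (C2 lithiation of a 1-methylimidazole), and the carbanion attacks the terminal nitrogen of the sulfonyl azide to give a triazenide that loses sulfinate (electrophilic azide transfer); no carbonyl is present to compete.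

Step 5
Reactants: 10 racemic [2-azido-5-(4-methoxybenzyl)-1-methyl-1H-imidazol-4-yl](4-methoxyphenyl)methanol
Product: 11 [2-azido-5-(4-methoxybenzyl)-1-methyl-1H-imidazol-4-yl](4-methoxyphenyl)methanone
Conditions: activated MnO2 (excess), CH2Cl2, rt, dark
Reagents that add atoms: none
Why: MnO2 oxidises the doubly benzylic-type secondary alcohol to the diaryl ketone under neutral conditions that leave the azide, the aryl ethers and the C5 methylene untouched.

Step 6
Reactants: 11 [2-azido-5-(4-methoxybenzyl)-1-methyl-1H-imidazol-4-yl](4-methoxyphenyl)methanone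
Product: 12 [2-amino-5-(4-methoxybenzyl)-1-methyl-1H-imidazol-4-yl](4-methoxyphenyl)methanone
Conditions: H2 (1 atm), Pd on CaCO3 poisoned with Pb(OAc)2, EtOH, rt
Reagents that add atoms: none
Why: Catalytic hydrogenation of an azide to the amine with loss of N2 over a poisoned palladium catalyst, which should spare the diaryl ketone and the benzylic C–C bonds; the conjugated 4-aroyl group also stabilises the 2-aminoimidazole against air oxidation.

Step 7
Reactants: 12 [2-amino-5-(4-methoxybenzyl)-1-methyl-1H-imidazol-4-yl](4-methoxyphenyl)methanone; 13 1-methylparabanic acid (1-methylimidazolidine-2,4,5-trione)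
Product: 15 4-{[5-(4-methoxybenzyl)-4-(4-methoxybenzoyl)-1-methyl-1H-imidazol-2-yl]amino}-1-methyl-1H-imidazole-2,5-dione, via O-silyl imidate 14 (not isolated)
Conditions: 13 (2 equiv), N,O-bis(trimethylsilyl)acetamide (4 equiv), MeCN, 80 °C; then 12, toluene, 110 °C; methanolic work-up
Reagents that add atoms: none
Why: The silylating agent turns the N3–H/C4=O lactam of 13 into an O-silyl imidate whose C4 is attacked by the exocyclic amino group with loss of silanol (addition–elimination, the silyl-imidate condensation used for naamidine-type acyl amidines); only the N–H side of 13 can form the imidate, which fixes the regiochemistry.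

Step 8
Reactants: 15 4-{[5-(4-methoxybenzyl)-4-(4-methoxybenzoyl)-1-methyl-1H-imidazol-2-yl]amino}-1-methyl-1H-imidazole-2,5-dione
Product: 16 4-({4-[(R)-hydroxy(4-methoxyphenyl)methyl]-5-(4-methoxybenzyl)-1-methyl-1H-imidazol-2-yl}amino)-1-methyl-1H-imidazole-2,5-dione
Conditions: RuCl(p-cymene)(TsDPEN) (2–5 mol %, enantiomer giving the (R)-carbinol), HCO2H/Et3N (1.1:1), DMF, 30 °C
Reagents that add atoms: none
Why: The ruthenium hydride formed from the precatalyst and formate passes hydride to the carbonyl carbon and the ligand N–H passes a proton to oxygen in a six-membered outer-sphere transition state, so the basic nitrogens of 15 need not bind the metal (Noyori–Ikariya asymmetric transfer hydrogenation). The closest known cases are ortho-substituted benzophenones and aryl N-heteroaryl ketones reduced with this catalyst family. No ring closes. The one stereocenter is set by the TsDPEN ligand: the coplanar, electron-rich 4-methoxyphenyl ring should take the place under the p-cymene ligand (C–H/π contact) that phenyl takes in acetophenone, and the imidazole ring, twisted by its C5 benzyl neighbour, the place of the small group, so that the appropriate ligand enantiomer gives the spatial arrangement of 16, which is R because imidazol-4-yl outranks the aryl ring. The step needs facial selectivity between two sp2 flanks and chemoselectivity for the ketone over the acyl amidine C=N and the imide carbonyls; the first rests on the twist and the electronic difference of the two rings, the second on the low electrophilicity of the push–pull amidine, and the nearly neutral formate medium should keep the ionisable carbinol intact.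

**Compound list**
1 | 4,5-diiodo-1-methyl-1H-imidazole | Cn1cnc(I)c1I | starting material
2 | 4-methoxybenzaldehyde | COc1ccc(C=O)cc1 | starting material
3 | (4-iodo-1-methylimidazol-5-yl)magnesium bromide | Cn1cnc(I)c1[Mg]Br | intermediate (not isolated)
4 | racemic (4-iodo-1-methyl-1H-imidazol-5-yl)(4-methoxyphenyl)methanol | Cn1cnc(I)c1C(O)c1ccc(OC)cc1 | intermediate
5 | 4-iodo-5-(4-methoxybenzyl)-1-methyl-1H-imidazole | Cn1cnc(I)c1Cc1ccc(OC)cc1 | intermediate
6 | [5-(4-methoxybenzyl)-1-methylimidazol-4-yl]magnesium chloride (LiCl complex) | COc1ccc(Cc2c([Mg]Cl)ncn2C)cc1 | intermediate (not isolated)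
7 | racemic [5-(4-methoxybenzyl)-1-methyl-1H-imidazol-4-yl](4-methoxyphenyl)methanol | COc1ccc(Cc2c(C(O)c3ccc(OC)cc3)ncn2C)cc1 | intermediate
8 | C2-lithio lithium alkoxide of 7 | COc1ccc(Cc2c(C(O[Li])c3ccc(OC)cc3)nc([Li])n2C)cc1 | intermediate (not isolated)
9 | lithium 3-tosyltriazenide at C2 (lithium alkoxide) | COc1ccc(Cc2c(C(O[Li])c3ccc(OC)cc3)nc(N=NN([Li])S(=O)(=O)c3ccc(C)cc3)n2C)cc1 | intermediate (not isolated)
10 | racemic [2-azido-5-(4-methoxybenzyl)-1-methyl-1H-imidazol-4-yl](4-methoxyphenyl)methanol | COc1ccc(Cc2c(C(O)c3ccc(OC)cc3)nc(N=[N+]=[N-])n2C)cc1 | intermediate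
11 | [2-azido-5-(4-methoxybenzyl)-1-methyl-1H-imidazol-4-yl](4-methoxyphenyl)methanone | COc1ccc(Cc2c(C(=O)c3ccc(OC)cc3)nc(N=[N+]=[N-])n2C)cc1 | intermediate
12 | [2-amino-5-(4-methoxybenzyl)-1-methyl-1H-imidazol-4-yl](4-methoxyphenyl)methanone | COc1ccc(Cc2c(C(=O)c3ccc(OC)cc3)nc(N)n2C)cc1 | intermediate
13 | 1-methylparabanic acid (1-methylimidazolidine-2,4,5-trione) | CN1C(=O)NC(=O)C1=O | starting material
14 | 1-methyl-4-(trimethylsilyloxy)-1H-imidazole-2,5-dione | CN1C(=O)N=C(O[Si](C)(C)C)C1=O | intermediate (not isolated)
15 | 4-{[5-(4-methoxybenzyl)-4-(4-methoxybenzoyl)-1-methyl-1H-imidazol-2-yl]amino}-1-methyl-1H-imidazole-2,5-dione | COc1ccc(Cc2c(C(=O)c3ccc(OC)cc3)nc(NC3=NC(=O)N(C)C3=O)n2C)cc1 | intermediate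
16 | 4-({4-[(R)-hydroxy(4-methoxyphenyl)methyl]-5-(4-methoxybenzyl)-1-methyl-1H-imidazol-2-yl}amino)-1-methyl-1H-imidazole-2,5-dione | COc1ccc(Cc2c([C@H](O)c3ccc(OC)cc3)nc(NC3=NC(=O)N(C)C3=O)n2C)cc1 | target

Total step count: 8. Longest linear sequence: 8 steps (1 to 16).

**Steps most likely to fail**

Step 8. Facial discrimination between the two aryl-type flanks may be poor, and the basic aminoimidazole and amidine nitrogens may slow the catalyst. Fallback by resolution instead of induction: setting out from 15, reduction with NaBH4 in MeOH/THF at −20 °C should give the racemic carbinol F1. Preparative chromatography on a chiral stationary phase (amylose tris(3,5-dimethylphenylcarbamate), supercritical CO2/MeOH) would separate 16 from the (S)-carbinol F2. F2 is returned to 15 with MnO2 in CH2Cl2 for another pass; the route is rejoined at 16.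

Step 7. The condensation may stall, because the 2-amino group is deactivated by conjugation with the 4-aroyl group and the silylated parabanic acid may decompose first on prolonged heating. Fallback by changing the order of events: setting out from 10, hydrogenation over Pd on CaCO3 poisoned with Pb(OAc)2 should give the racemic amino carbinol F3, whose amino group has no conjugated carbonyl. Condensation with 13 and N,O-bis(trimethylsilyl)acetamide in toluene is expected to give the amidine with the hydroxyl held in the flask as the trimethylsilyl ether F4. Aqueous methanol work-up frees the racemic carbinol F1, and MnO2 in CH2Cl2 oxidises it to 15, where the route is rejoined.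

Step 4. Metalation of the alkoxide may be incomplete or the dianion poorly soluble, and the lithium alkoxide may compete for the sulfonyl azide by sulfonyl transfer. Fallback with the hydroxyl masked: setting out from 7, TBSCl and imidazole in DMF give the tert-butyldimethylsilyl ether F5. n-BuLi (1.1 equiv) in THF at −78 °C gives the C2-lithio silyl ether F6, TsN3 gives the lithium tosyltriazenide F7, which collapses to the azido silyl ether F8. Bu4NF in THF removes the silyl group and rejoins the route at 10.

**Further compounds**
F1 | step 8 | racemic 4-({4-[hydroxy(4-methoxyphenyl)methyl]-5-(4-methoxybenzyl)-1-methyl-1H-imidazol-2-yl}amino)-1-methyl-1H-imidazole-2,5-dione | COc1ccc(Cc2c(C(O)c3ccc(OC)cc3)nc(NC3=NC(=O)N(C)C3=O)n2C)cc1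
F2 | step 8 | 4-({4-[(S)-hydroxy(4-methoxyphenyl)methyl]-5-(4-methoxybenzyl)-1-methyl-1H-imidazol-2-yl}amino)-1-methyl-1H-imidazole-2,5-dione | COc1ccc(Cc2c([C@@H](O)c3ccc(OC)cc3)nc(NC3=NC(=O)N(C)C3=O)n2C)cc1
F3 | step 7 | racemic [2-amino-5-(4-methoxybenzyl)-1-methyl-1H-imidazol-4-yl](4-methoxyphenyl)methanol | COc1ccc(Cc2c(C(O)c3ccc(OC)cc3)nc(N)n2C)cc1
F4 | step 7 | racemic trimethylsilyl ether of F1 | COc1ccc(Cc2c(C(O[Si](C)(C)C)c3ccc(OC)cc3)nc(NC3=NC(=O)N(C)C3=O)n2C)cc1
F5 | step 4 | racemic tert-butyldimethylsilyl ether of 7 | COc1ccc(Cc2c(C(O[Si](C)(C)C(C)(C)C)c3ccc(OC)cc3)ncn2C)cc1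
F6 | step 4 | C2-lithio derivative of F5 | COc1ccc(Cc2c(C(O[Si](C)(C)C(C)(C)C)c3ccc(OC)cc3)nc([Li])n2C)cc1
F7 | step 4 | lithium 3-tosyltriazenide at C2 of F5 | COc1ccc(Cc2c(C(O[Si](C)(C)C(C)(C)C)c3ccc(OC)cc3)nc(N=NN([Li])S(=O)(=O)c3ccc(C)cc3)n2C)cc1
F8 | step 4 | racemic 2-azido tert-butyldimethylsilyl ether | COc1ccc(Cc2c(C(O[Si](C)(C)C(C)(C)C)c3ccc(OC)cc3)nc(N=[N+]=[N-])n2C)cc1
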